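**Retrosynthetic overview**

- The target is hypholomine B, a dimer of hispidin. Both 2-pyranone rings are bought intact as triacetic acid lactone, so the dihydrofuran is the only ring made, and it is made last; the final operation is removal of four aryl TBS ethers and one enol acetate.
- The dihydrofuran is cut at C3–C3a and O1–C2. C3 of one complete hispidin unit, normally the nucleophilic carbon of the 1,3-dicarbonyl, is made electrophilic as its phenyliodonium ylide / rhodium carbene (an enolonium equivalent). It is joined to the normally nucleophilic styrene carbon next to the pyranone of a second complete hispidin unit. A chiral dirhodium carboxylate sets C3 and trans ring closure sets C2.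
- Both partners come from one precursor, di-O-TBS-hispidin: O-acetylation gives the alkene partner, PhI(OAc)2 gives the ylide partner.
- Di-O-TBS-hispidin comes from the dianion of triacetic acid lactone and bis-TBS protocatechualdehyde (vinylogous aldol, then dehydration).

Assumption: the (S)-configured dirhodium catalyst of step 4 is taken to give the (2R,3R) series; if the first run shows the opposite sense, its mirror-image (R)-catalyst is used with nothing else changed.

**Step 1**
Reactants: 1 protocatechualdehyde (3,4-dihydroxybenzaldehyde)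
Product: 2 bis-TBS protocatechualdehyde [3,4-bis(tert-butyldimethylsilyloxy)benzaldehyde]
Conditions: TBSCl (2.3 equiv), imidazole (5 equiv), DMF, 0 °C → rt
Reagents that add atoms: tert-butyldimethylsilyl chloride, CC(C)(C)[Si](C)(C)Cl
Why: Imidazole-promoted silyl ether formation on both phenols; the aryl silyl ethers keep the ring electron-rich for step 4 and are later removed with fluoride; no stereocentre is involved.

**Step 2**
Reactants: 2 bis-TBS protocatechualdehyde; 3 triacetic acid lactone (4-hydroxy-6-methyl-2H-pyran-2-one)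
Product: 5 di-O-TBS-hispidin [6-{(E)-2-[3,4-bis(tert-butyldimethylsilyloxy)phenyl]ethenyl}-4-hydroxy-2H-pyran-2-one], via racemic aldol adduct 4 (not isolated)
Conditions: 3 (1.2 equiv), commercial LiN(iPr)2 (2.5 equiv), THF–DMPU, −78 °C, 1 h; add 2, −78 → −20 °C; cold 1 M HCl quench, extract, concentrate; then TsOH·H2O (5 mol%), toluene, 80 °C
Reagents that add atoms: none
Why: The O,C-dianion of 3 reacts at its more basic 6-CH2 terminus with the aldehyde (vinylogous aldol addition), and the p-silyloxybenzylic alcohol 4 then loses water under acid catalysis (E1 dehydration) to give only the conjugated E-alkene.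

**Step 3**
Reactants: 5 di-O-TBS-hispidin
Product: 6 di-O-TBS-hispidin 4-O-acetate [6-{(E)-2-[3,4-bis(tert-butyldimethylsilyloxy)phenyl]ethenyl}-2-oxo-2H-pyran-4-yl acetate]
Conditions: Ac2O (1.2 equiv), pyridine (2 equiv), CH2Cl2, 0 °C, 1 h (no DMAP)
Reagents that add atoms: acetic anhydride, CC(=O)OC(C)=O
Why: O-acylation of the acidic vinylogous acid; the enol acetate removes the O–H that would quench the carbene and deactivates C3/C5 of this pyranone toward the electrophile of step 4, leaving the styrene as the most nucleophilic site.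

**Step 4**
Reactants: 5 di-O-TBS-hispidin (1.0 equiv); 6 di-O-TBS-hispidin 4-O-acetate (3.0 equiv); 7 (diacetoxyiodo)benzene
Product: 9 penta-protected hypholomine B [6-[(2R,3R)-2-[3,4-bis(tert-butyldimethylsilyloxy)phenyl]-6-{(E)-2-[3,4-bis(tert-butyldimethylsilyloxy)phenyl]ethenyl}-4-oxo-2,3-dihydro-4H-furo[3,2-c]pyran-3-yl]-2-oxo-2H-pyran-4-yl acetate], via phenyliodonium ylide 8 (not isolated)
Conditions: 5, 7 (1.05 equiv), MgO (2.5 equiv), 4 Å MS, CH2Cl2, 0 °C, dark, 1 h, filter under argon; filtrate added over 6 h to 6 and Rh2(S-NTTL)4 {dirhodium tetrakis[N-(1,8-naphthaloyl)-(S)-tert-leucinate], 2 mol%}, CH2Cl2, 0 °C → rt; neutral silica, excess 6 recovered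
Reagents that add atoms: none
Why: Proposed new method: PhI(OAc)2 converts the normally nucleophilic C3 of 5 into the iodonium ylide 8, which hands that carbon to the divalent-rhodium catalyst as an electrophilic acceptor/acceptor carbene with loss of PhI (an enolonium equivalent); the carbene carbon bonds to the styrene carbon next to the pyranone of 6 (normally an enol-like, nucleophilic position) because this places the developing positive charge on the benzylic carbon para to a silyloxy group, and the rhodium-bound enolate oxygen O4 then closes on that carbon anti to the pyranonyl group (formal [3+2] cycloaddition, trans-dihydrofuran); C3 is set in the C–C bond-forming event inside the chiral tert-leucinate pocket and C2 follows as trans; slow addition into excess 6 keeps the carbene away from the styryl groups of 8 and 9; closest known reaction type: dirhodium-carboxylate-catalysed [3+2] annulation of iodonium ylides or diazo compounds of cyclic 1,3-dicarbonyls (4-hydroxycoumarin, cyclohexane-1,3-dione) with styrenes such as trans-anethole to give trans-2-aryl-3-substituted 2,3-dihydrofurans, together with the enantioselective cyclopropanations of in-situ iodonium ylides by the same catalyst family.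

**Step 5**
Reactants: 9 penta-protected hypholomine B
Product: 11 hypholomine B [(2R,3R)-2-(3,4-dihydroxyphenyl)-6-[(E)-2-(3,4-dihydroxyphenyl)ethenyl]-3-(4-hydroxy-2-oxo-2H-pyran-6-yl)-2,3-dihydro-4H-furo[3,2-c]pyran-4-one], via tetrasilyl ether 10 (not isolated)
Conditions: imidazole (20 mol%), MeOH–THF, rt, argon; concentrate; then HF·pyridine, pyridine, THF, 0 °C → rt, argon
Reagents that add atoms: none
Why: Imidazole-catalysed methanolysis cleaves the activated enol acetate (a vinylogous anhydride) under neutral conditions and fluoride-mediated desilylation then frees the four phenols; the medium is never basic, so retro-oxa-Michael opening of the dihydrofuran (the only racemisation pathway) is avoided and both stereocentres are retained.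

**Compound list**

1 | 3,4-dihydroxybenzaldehyde (protocatechualdehyde) | O=Cc1ccc(O)c(O)c1 | starting material
2 | 3,4-bis(tert-butyldimethylsilyloxy)benzaldehyde | O=Cc1ccc(O[Si](C)(C)C(C)(C)C)c(O[Si](C)(C)C(C)(C)C)c1 | intermediate
3 | 4-hydroxy-6-methyl-2H-pyran-2-one (triacetic acid lactone) | Cc1cc(O)cc(=O)o1 | starting material
4 | rac-6-{2-[3,4-bis(tert-butyldimethylsilyloxy)phenyl]-2-hydroxyethyl}-4-hydroxy-2H-pyran-2-one | OC(Cc1cc(O)cc(=O)o1)c1ccc(O[Si](C)(C)C(C)(C)C)c(O[Si](C)(C)C(C)(C)C)c1 | intermediate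
5 | 6-{(E)-2-[3,4-bis(tert-butyldimethylsilyloxy)phenyl]ethenyl}-4-hydroxy-2H-pyran-2-one (di-O-TBS-hispidin) | O=c1cc(O)cc(/C=C/c2ccc(O[Si](C)(C)C(C)(C)C)c(O[Si](C)(C)C(C)(C)C)c2)o1 | intermediate
6 | 6-{(E)-2-[3,4-bis(tert-butyldimethylsilyloxy)phenyl]ethenyl}-2-oxo-2H-pyran-4-yl acetate | CC(=O)Oc1cc(/C=C/c2ccc(O[Si](C)(C)C(C)(C)C)c(O[Si](C)(C)C(C)(C)C)c2)oc(=O)c1 | intermediate
7 | (diacetoxyiodo)benzene, PhI(OAc)2 | CC(=O)OI(OC(C)=O)c1ccccc1 | starting material
8 | 6-{(E)-2-[3,4-bis(tert-butyldimethylsilyloxy)phenyl]ethenyl}-2-oxo-3-(phenyliodonio)-2H-pyran-4-olate (phenyliodonium ylide of 5) | O=C1OC(/C=C/c2ccc(O[Si](C)(C)C(C)(C)C)c(O[Si](C)(C)C(C)(C)C)c2)=CC([O-])=C1[I+]c1ccccc1 | intermediate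
9 | 6-[(2R,3R)-2-[3,4-bis(tert-butyldimethylsilyloxy)phenyl]-6-{(E)-2-[3,4-bis(tert-butyldimethylsilyloxy)phenyl]ethenyl}-4-oxo-2,3-dihydro-4H-furo[3,2-c]pyran-3-yl]-2-oxo-2H-pyran-4-yl acetate | O=c1cc(OC(C)=O)cc([C@@H]2c3c(cc(/C=C/c4ccc(O[Si](C)(C)C(C)(C)C)c(O[Si](C)(C)C(C)(C)C)c4)oc3=O)O[C@H]2c2ccc(O[Si](C)(C)C(C)(C)C)c(O[Si](C)(C)C(C)(C)C)c2)o1 | intermediate
10 | (2R,3R)-2-[3,4-bis(tert-butyldimethylsilyloxy)phenyl]-6-{(E)-2-[3,4-bis(tert-butyldimethylsilyloxy)phenyl]ethenyl}-3-(4-hydroxy-2-oxo-2H-pyran-6-yl)-2,3-dihydro-4H-furo[3,2-c]pyran-4-one | O=c1cc(O)cc([C@@H]2c3c(cc(/C=C/c4ccc(O[Si](C)(C)C(C)(C)C)c(O[Si](C)(C)C(C)(C)C)c4)oc3=O)O[C@H]2c2ccc(O[Si](C)(C)C(C)(C)C)c(O[Si](C)(C)C(C)(C)C)c2)o1 | intermediate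
11 | (2R,3R)-2-(3,4-dihydroxyphenyl)-6-[(E)-2-(3,4-dihydroxyphenyl)ethenyl]-3-(4-hydroxy-2-oxo-2H-pyran-6-yl)-2,3-dihydro-4H-furo[3,2-c]pyran-4-one (hypholomine B, CNP0229149.3) | O=c1cc(O)cc([C@@H]2c3c(cc(/C=C/c4ccc(O)c(O)c4)oc3=O)O[C@H]2c2ccc(O)c(O)c2)o1 | target

**Totals**

Total step count: 5. Longest linear sequence: 5 steps (1 → 2 → 5 → 6 → 9 → 11; compound 5 also feeds step 4 directly as the ylide partner).

**Steps most likely to fail, with fallbacks**

Step 4 is the main risk. The alkene of 6 is only moderately nucleophilic. The carbene may also attack the styryl group of 8 or 9 and give oligomers. A minor isomer closed through the lactone carbonyl oxygen is possible. The enantioselectivity of this catalyst family on a 1,2-disubstituted, pyranonyl-bearing styrene is unproven. The fallback sets out from 5 and 6 and replaces carbene transfer by a one-electron oxidative annulation followed by resolution. Ag2CO3 on Celite in MeCN at 70 °C oxidises 5 to its C3 radical, which adds to the same alkene carbon of 6. The benzylic radical is oxidised by monovalent silver to the cation and closed by O4. This gives racemic trans material, that is 9 together with its mirror image, the (2S,3S)-enantiomer of 9 F1. Preparative HPLC on a chiral stationary phase removes F1, and the route is rejoined at 9.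

Step 2 is the second risk. The dianion aldol may be low-yielding, or aryl silyl ethers may be lost under the strongly basic and then acidic conditions. The fallback sets out from 2 and builds the pyranone ring instead of extending a preformed one. Horner–Wadsworth–Emmons olefination of 2 with diethyl [2-(methoxy(methyl)amino)-2-oxoethyl]phosphonate (NaH, THF, 0 °C) gives the (E)-cinnamoyl Weinreb amide F2. Acylation of the lithium dienolate of 2,2,6-trimethyl-4H-1,3-dioxin-4-one (LiN(iPr)2, THF, −78 °C) with F2 gives the styryl keto-dioxinone F3. Heating F3 in toluene at 110 °C expels acetone, and the acylketene is trapped by its own enol to close the 4-hydroxy-2-pyranone. The route is rejoined at 5.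

Step 5 is the third risk. The free bis-catechol may oxidise, or may be hard to separate from fluoride and pyridinium salts. The fallback sets out from 9 and passes through a stable, purifiable peracetate instead of liberating the polyphenol directly. HF·pyridine in THF removes the four silyl groups to give the tetraphenol mono-acetate F4. F4 is not isolated but treated in the same flask with Ac2O/pyridine to give hypholomine B pentaacetate F5. F5 can be chromatographed and recrystallised, which also offers an upgrade of enantiomeric purity. Neutral deacetylation of F5 (NH4OAc, degassed MeOH, rt) then rejoins the route at 11.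

**Further compounds**

F1 | step 4 | 6-[(2S,3S)-2-[3,4-bis(tert-butyldimethylsilyloxy)phenyl]-6-{(E)-2-[3,4-bis(tert-butyldimethylsilyloxy)phenyl]ethenyl}-4-oxo-2,3-dihydro-4H-furo[3,2-c]pyran-3-yl]-2-oxo-2H-pyran-4-yl acetate (enantiomer of 9) | O=c1cc(OC(C)=O)cc([C@H]2c3c(cc(/C=C/c4ccc(O[Si](C)(C)C(C)(C)C)c(O[Si](C)(C)C(C)(C)C)c4)oc3=O)O[C@@H]2c2ccc(O[Si](C)(C)C(C)(C)C)c(O[Si](C)(C)C(C)(C)C)c2)o1
F2 | step 2 | (E)-3-[3,4-bis(tert-butyldimethylsilyloxy)phenyl]-N-methoxy-N-methylprop-2-enamide | CON(C)C(=O)/C=C/c1ccc(O[Si](C)(C)C(C)(C)C)c(O[Si](C)(C)C(C)(C)C)c1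
F3 | step 2 | 6-{(E)-4-[3,4-bis(tert-butyldimethylsilyloxy)phenyl]-2-oxobut-3-en-1-yl}-2,2-dimethyl-4H-1,3-dioxin-4-one | CC1(C)OC(=O)C=C(CC(=O)/C=C/c2ccc(O[Si](C)(C)C(C)(C)C)c(O[Si](C)(C)C(C)(C)C)c2)O1
F4 | step 5 | 6-[(2R,3R)-2-(3,4-dihydroxyphenyl)-6-[(E)-2-(3,4-dihydroxyphenyl)ethenyl]-4-oxo-2,3-dihydro-4H-furo[3,2-c]pyran-3-yl]-2-oxo-2H-pyran-4-yl acetate | O=c1cc(OC(C)=O)cc([C@@H]2c3c(cc(/C=C/c4ccc(O)c(O)c4)oc3=O)O[C@H]2c2ccc(O)c(O)c2)o1
F5 | step 5 | hypholomine B pentaacetate, 6-[(2R,3R)-2-(3,4-diacetoxyphenyl)-6-[(E)-2-(3,4-diacetoxyphenyl)ethenyl]-4-oxo-2,3-dihydro-4H-furo[3,2-c]pyran-3-yl]-2-oxo-2H-pyran-4-yl acetate | O=c1cc(OC(C)=O)cc([C@@H]2c3c(cc(/C=C/c4ccc(OC(C)=O)c(OC(C)=O)c4)oc3=O)O[C@H]2c2ccc(OC(C)=O)c(OC(C)=O)c2)o1
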